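Labels used throughout: Ca = ring CH carrying the methylene-alkene arm, Cb = ring CH2, Cc = CMe2, Cd = ring CH carrying the 3-oxobutyl arm; ArF = 2,3,5,6-tetrafluoro-4-(trifluoromethyl)phenyl. Compound numbers are those of the steps and of the list at the end: acid 1, aniline 2, acid chloride 3, anilide 4, ynone 5, alkynyl ketal 6, alkenylzirconium 7, alkenyl iodide 8, coupling product 9, saturated anilide 10, N-Boc imide 11, cis ester 12, trans ester 13, N-methoxy-N-methylamide 14, bromide 15, Grignard reagent 16, ketone 17, methylene compound 18, keto alcohol 19, linoleic acid 20, IN0146 21.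

## Analysis of the target

IN0146 21 is a monocyclic cyclobutane in which Ca carries a 1,1-disubstituted alkene whose second substituent is a three-carbon chain ending in the linoleate ester oxygen, Cb is a methylene, Cc is a quaternary CMe2 and Cd carries a 3-oxobutyl chain. The only stereocentres are the adjacent ring carbons Ca (S) and Cd (R), and the two arms are trans, the less strained arrangement on a four-membered ring. Cd has no acidifying neighbour and sits next to the quaternary Cc, so its configuration has to be installed directly under catalyst control, whereas Ca can be corrected by equilibration for as long as it bears a carbonyl group. The sensitive groups are the skipped (9Z,12Z)-diene of the acyl chain (autoxidation, isomerisation, no hydrogenation once it is present), the methyl ketone (to be masked against organometallic and ylide reagents), the ester, and the 1,1-disubstituted alkene on the strained ring, whose protonation would give a cyclobutylcarbinyl cation prone to ring expansion. The difficulty is absolute stereocontrol on a small carbocycle without a heteroatom handle, with two different functionalised carbon arms on adjacent carbons, one of them neopentylic. The strategy rests on one feature: if the oxobutyl arm is taken off Cd and the alkene carbon on Ca is taken back to a carboxyl carbon, the commercial acid 1 remains. Its mirror plane runs through Ca and Cc, so Cb and Cd are enantiotopic methylenes, and a chiral catalyst that functionalises one of them on the face of the carboxyl-derived directing group creates Cd and Ca in a single event.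

## Retrosynthetic reasoning

Ester C–O bond, 21 to 19 and 20. The acyl chain is attached last, because the skipped diene tolerates neither the hydrogenation nor the strongly basic and organometallic steps needed earlier. The forward reaction only has to acylate a primary alcohol under neutral conditions in the presence of a methyl ketone.

Protecting groups, 19 to 18. The primary alcohol is carried as its tert-butyldimethylsilyl ether and the ketone as its dioxolane. Both fall in dilute aqueous acid, so one operation releases 19, and the ketone stays masked through every nucleophilic step.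

Exocyclic C=CH2, 18 to 17. The alkene carbon on Ca is traced back to a ketone carbon. A 1,1-disubstituted alkene is best made by methylenation of a ketone, and a ketone on Ca keeps that centre equilibrating toward trans while the arm is built.

Bond between that carbonyl carbon and the propyl chain, 17 to 14 and 16 (from 15). The three-carbon chain with its protected oxygen arrives as Grignard reagent 16. The N-methoxy-N-methylamide 14 is the acyl partner because its chelated adduct cannot take up a second equivalent.

Acyl substitution and correction at Ca, 14 to 13 to 11 to 10. The anilide nitrogen of 10 is acidic, so base turns it into an unreactive amidate, and acidic methanolysis would cost the ketal. The nitrogen is therefore acylated to the imide 11, which basic methanolysis cleaves. The same base equilibrates the first-formed cis ester 12 to the trans ester 13, and this is where Ca receives its final configuration.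

Alkene saturation, 10 to 9. The two-carbon link between Cd and the masked ketone is introduced as an E alkene and hydrogenated at once, before any other alkene exists in the molecule.

Key disconnection, bond from Cd to the first carbon of the oxobutyl arm, 9 to 4 and 8. Cutting here reduces the ring to the symmetric anilide 4, made in one step from 1, and places all four carbons of the arm in the single partner 8. The forward reaction must cleave one of four β C–H bonds, the one on Cd that lies cis to the amide, and it must stop after one coupling. The carbonyl group of the arm passes through this step as the dioxolane of 8 for three reasons. A free carbonyl group conjugated to the C–I bond would turn the iodine-bearing carbon into an acceptor that the amidate nitrogen of 4 could attack by addition–elimination. A free enone held cis to the acidic N–H after the coupling would invite conjugate addition of nitrogen and closure of a five-membered ring. The ketone has to be masked for the later organometallic steps in any case, so with 8 the partner is an ordinary E alkenyl iodide and one protection step is saved.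

Precursors, 4 to 1 and 2 through 3, and 8 to 6 to 5. The anilide 4 is made by acylation of the weakly nucleophilic aniline 2 with acid chloride 3. The iodide 8 comes from ketalisation of ynone 5 and syn hydrometalation–iodination of alkyne 6. This fixes the E geometry, which an anti hydroiodination of 5 would not do, since it places iodine cis to the carbonyl group.

## Alternatives that were turned down

Alternative 1: The ring bonds Ca–Cb and Cd–Cc are cut, so the cyclobutane is assembled from the C=C bond of cyclohex-2-en-1-one A1 and 2-methylpropene A2, with the six-membered ring of A1 serving as a carrier that is opened later. In the forward key step A1, bound to a chiral oxazaborolidine–AlBr3 Lewis acid that shields one face and shifts its absorption to longer wavelength, is irradiated with A2. Addition with the innate head-to-tail polarity should give the cis-fused ketone (1R,6R)-7,7-dimethylbicyclo[4.2.0]octan-2-one A3, in which C6 is Cd with the target configuration and C1 is Ca.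
- For: A3 would hold two new ring bonds and both stereocentres, made from two bulk chemicals in one step. The cis fusion of A3 is harmless because Ca is epimerised later. All six carbons of the carrier ring end up in the target (C3 to C5 in the oxobutyl arm, C2 as the carbon on Ca).
- Against: the carrier ring of A3 must be cut between C2 and C3 after a methyl group has been put on C3. That means regioselective methylation, regioselective enol ether formation and ozonolysis before the acid stage is reached, followed by ketalisation, esterification and epimerisation to arrive at a compound like 13. The photoreaction of A1 with A2 needs low-temperature irradiation, a large charge of an air-sensitive Lewis acid and a condensed gas in excess, and its throughput is limited by photon flux.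
- Comparison: on precedent for the key bond formation with exactly these two partners this alternative is stronger. The step count from A3 to the trans ester stage is about the same. The chosen strategy offers in its place purely thermal steps, no degradative C–C cleavage, a purchased ring, and the complete four-carbon arm delivered at the correct oxidation level by the bond-forming step itself.

Alternative 2: The bonds Ca–Cd and Cc–CH3 are cut, with a transient Ca–Cc bond. The precursor is the acyclic diazo ester tert-butyl (4E)-2-diazo-4-methyl-7-(2-methyl-1,3-dioxolan-2-yl)hept-4-enoate A4. In the forward key step the divalent rhodium carboxylate Rh2(NTTL)4, as the single enantiomer that leads to the target series, should convert A4 by intramolecular cyclopropanation into the bicyclobutane tert-butyl 3-methyl-2-exo-[2-(2-methyl-1,3-dioxolan-2-yl)ethyl]bicyclo[1.1.0]butane-1-carboxylate A5. In the same flask MeMgCl with CuBr·SMe2 and PBu3 would add a methyl group to the bridgehead Cc of A5, breaking the central Ca–Cc bond. Protonation of the enolate at Ca would give tert-butyl (1S,2R)-3,3-dimethyl-2-[2-(2-methyl-1,3-dioxolan-2-yl)ethyl]cyclobutane-1-carboxylate A6.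
- For: A6 is the tert-butyl analogue of 13, reached in one flask with the ring, the quaternary carbon and the ketal in place. The catalyst loading is low and the absolute configuration at Cd is catalyst-controlled.
- Against: A4 is a purely aliphatic, trisubstituted alkene, so 1,2-hydride migration from Cb to the carbenoid competes with cyclopropanation to A5. The cuprate would have to attack a bridgehead of A5 that already bears a methyl group and create a quaternary centre, which is a more demanding ring opening than attack at an unsubstituted bridgehead. A4 itself needs about five steps (a geometrically defined allylic halide, acetoacetate alkylation, deacylative diazo transfer) and is a diazo compound to be handled on scale.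
- Comparison: this alternative is stronger in convergence at the key step, and A6 may not need a separate epimerisation. It stacks two unproven events, the formation of A5 and its opening, where the chosen strategy has one. Its precursor A4 is also longer to make than 4 and 8 together (three steps).

Alternative 3: The bond from Ca to the alkene carbon is cut. The partners are methyl 4,4-dimethylcyclobut-1-ene-1-carboxylate A7 and the internal alkenylboronate tert-butyldimethyl{[4-(4,4,5,5-tetramethyl-1,3,2-dioxaborolan-2-yl)pent-4-en-1-yl]oxy}silane A8. In the forward key step the monovalent rhodium complex [Rh(OH)(cod)]2 with a chiral diene or BINAP would transfer the alkenyl group of A8 to Ca of A7. Protonation of the rhodium enolate at Cd, with base equilibration if needed, would give methyl (1R,2S)-2-[5-(tert-butyldimethylsilyloxy)pent-1-en-2-yl]-4,4-dimethylcyclobutane-1-carboxylate A9.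
- For: A9 would hold the complete alkene arm, with its methylene group and protected alcohol, after one step, so steps 8 to 10 of the chosen route have no counterpart. Ca is an unhindered β-carbon of A7, and trans is the thermodynamic outcome for A9.
- Against: A7 is not a catalogue compound and its ring would have to be made first. A8, like other boron reagents substituted at the carbon bearing boron, transmetalates slowly to rhodium and is prone to protodeboronation. After the key step the ester of A9 on Cd, next to the quaternary Cc, must be extended by three carbons to the oxobutyl chain in the presence of the 1,1-disubstituted alkene (reduction, olefination with an acetonyl phosphorane, chemoselective conjugate reduction), and hydrogenation is excluded.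
- Comparison: this alternative is stronger for the alkene arm, weaker for the oxobutyl arm and for access to the starting ring, and overall no shorter once A7 has been made and A9 has been extended. The chosen strategy offers a purchasable ring and puts the catalytic step on the harder problem, the arm on the hindered Cd, leaving the alkene arm to ordinary carbonyl chemistry.

Key step: step 4

Remarks on the chemistry:
- The methyl ketone is carried through the key step as its ethylene ketal, so the alkenyl partner is 8 and the coupling product is 9.
- Assumption: the sense of induction of the ligand cannot be derived from structure. The (S,S) ligand is written, and its (R,R) antipode, equally accessible from the amino acids, is used if a first trial shows the opposite sense.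

## Route

Step 1
Reactants: 1 3,3-dimethylcyclobutane-1-carboxylic acid; 2 2,3,5,6-tetrafluoro-4-(trifluoromethyl)aniline
Product: 4 N-[2,3,5,6-tetrafluoro-4-(trifluoromethyl)phenyl]-3,3-dimethylcyclobutane-1-carboxamide, via 3,3-dimethylcyclobutane-1-carbonyl chloride 3 (not isolated)
Conditions: (COCl)2, DMF (cat.), CH2Cl2, 0 °C to rt; concentrate; then 2, toluene, reflux
Reagents that add atoms: none
Why: Acid chloride formation under DMF catalysis followed by N-acylation; the electron-poor aniline is a weak nucleophile, so the neat acid chloride is heated with it without base. No stereocentre is involved.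

Step 2
Reactants: 5 but-3-yn-2-one
Product: 6 2-ethynyl-2-methyl-1,3-dioxolane
Conditions: TMSOCH2CH2OTMS (1.2 equiv), TMSOTf (5 mol %), CH2Cl2, −78 to −20 °C; pyridine quench
Reagents that add atoms: 1,2-bis(trimethylsilyloxy)ethane, C[Si](C)(C)OCCO[Si](C)(C)C
Why: Silyl-transfer ketalisation is driven by formation of hexamethyldisiloxane, and at low temperature it avoids conjugate addition of a free diol to the ynone.

Step 3
Reactants: 6 2-ethynyl-2-methyl-1,3-dioxolane
Product: 8 2-[(E)-2-iodoethenyl]-2-methyl-1,3-dioxolane, via alkenylzirconocene chloride 7 (not isolated)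
Conditions: Cp2Zr(H)Cl (1.2 equiv), THF, rt, dark; then I2, 0 °C
Reagents that add atoms: iodine, II
Why: Hydrozirconation of a terminal alkyne is a syn addition that places zirconium on the terminal carbon, and iodinolysis of the C–Zr bond proceeds with retention, so the E alkenyl iodide should result. The ketal is inert to both reagents.

Step 4
Reactants: 4 N-[2,3,5,6-tetrafluoro-4-(trifluoromethyl)phenyl]-3,3-dimethylcyclobutane-1-carboxamide; 8 2-[(E)-2-iodoethenyl]-2-methyl-1,3-dioxolane
Product: 9 (1R,2R)-N-[2,3,5,6-tetrafluoro-4-(trifluoromethyl)phenyl]-3,3-dimethyl-2-[(E)-2-(2-methyl-1,3-dioxolan-2-yl)ethenyl]cyclobutane-1-carboxamide (cis)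
Conditions: Pd(OAc)2 (10 mol %), N-[(1S)-1-[(4S)-4-benzyl-4,5-dihydro-1,3-oxazol-2-yl]-2,2-dimethylpropyl]acetamide (20 mol %), Ag2CO3 (1.5 equiv), 8 (1.5 equiv), t-AmylOH, 70 °C
Reagents that add atoms: none
Why: The closest known reaction type is the enantioselective β-C(sp3)–H alkenylation of cyclobutanecarboxamides carrying this acidic N-aryl group, catalysed by divalent palladium with acetyl-protected aminomethyl oxazoline ligands and alkenyl iodides. The amidate of 4 binds palladium and the ligand's acetamide acts as internal base in a concerted metalation–deprotonation of one β C–H bond cis to the amide, giving a five-membered palladacycle fused to the ring. Oxidative addition of 8 gives tetravalent palladium, C–C reductive elimination follows with retention at both carbons, Ag2CO3 takes up iodide and returns divalent palladium, and no ring is closed, the only new skeletal bond being the one from Cd to the alkenyl carbon. Cd is set by the ligand, which chooses between the enantiotopic methylenes Cb and Cd in the C–H cleavage, and Ca becomes stereogenic as a consequence, its cis relationship to the new arm being dictated by the palladacycle because the metal reaches only hydrogens on the amide face. The step needs mono- over dialkenylation, which the added crowding on the amide face and the modest excess of 8 should secure. It also needs clean reaction at the C–I bond, which the ketal secures, since 8 is a plain alkenyl iodide that cannot alkenylate the amidate nitrogen by addition–elimination and 9 holds no Michael acceptor that could close onto the anilide nitrogen. The open point is the quaternary Cc next to both methylenes, which may slow palladation, whereas the methyl C–H bonds are out of reach of the directing group.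

Step 5
Reactants: 9 (1R,2R)-N-[2,3,5,6-tetrafluoro-4-(trifluoromethyl)phenyl]-3,3-dimethyl-2-[(E)-2-(2-methyl-1,3-dioxolan-2-yl)ethenyl]cyclobutane-1-carboxamide
Product: 10 (1R,2R)-N-[2,3,5,6-tetrafluoro-4-(trifluoromethyl)phenyl]-3,3-dimethyl-2-[2-(2-methyl-1,3-dioxolan-2-yl)ethyl]cyclobutane-1-carboxamide (cis)
Conditions: H2 (1 atm), 10% Pd/C, EtOAc, rt
Reagents that add atoms: none
Why: Heterogeneous catalytic hydrogenation of a disubstituted alkene; the stereocentres are not touched, and aryl C–F bonds and the ketal should survive neutral conditions at 1 atm.

Step 6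
Reactants: 10 (1R,2R)-N-[2,3,5,6-tetrafluoro-4-(trifluoromethyl)phenyl]-3,3-dimethyl-2-[2-(2-methyl-1,3-dioxolan-2-yl)ethyl]cyclobutane-1-carboxamide
Product: 11 tert-butyl N-{(1R,2R)-3,3-dimethyl-2-[2-(2-methyl-1,3-dioxolan-2-yl)ethyl]cyclobutane-1-carbonyl}-N-[2,3,5,6-tetrafluoro-4-(trifluoromethyl)phenyl]carbamate
Conditions: Boc2O (2.5 equiv), DMAP (0.3 equiv), MeCN, rt to 40 °C
Reagents that add atoms: di-tert-butyl dicarbonate, CC(C)(C)OC(=O)OC(=O)OC(C)(C)C
Why: DMAP-catalysed N-acylation of the acidic anilide N–H (amide activation) gives an imide that can no longer form an amidate and whose acyl C–N bond is open to nucleophiles under non-acidic conditions, which the ketal requires.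

Step 7
Reactants: 11 tert-butyl N-{(1R,2R)-3,3-dimethyl-2-[2-(2-methyl-1,3-dioxolan-2-yl)ethyl]cyclobutane-1-carbonyl}-N-[2,3,5,6-tetrafluoro-4-(trifluoromethyl)phenyl]carbamate
Product: 13 methyl (1S,2R)-3,3-dimethyl-2-[2-(2-methyl-1,3-dioxolan-2-yl)ethyl]cyclobutane-1-carboxylate, via cis methyl ester 12 (not isolated)
Conditions: NaOMe (3 equiv), MeOH/THF, 0 °C to rt; then 60 °C; aq. NH4Cl
Reagents that add atoms: sodium methoxide, [Na+].[O-]C
Why: Nucleophilic acyl substitution: methoxide attacks the acyl carbonyl and expels the stabilised carbamate anion, giving 12. The same base then exchanges the ester α-hydrogen at Ca, and the equilibrium should lie on the trans side because in the cis isomer the ester is pressed against the Cd chain, itself buttressed by the gem-dimethyl group. Ca is thus set as (S) under thermodynamic control; Cd carries no acidic hydrogen and is untouched.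

Step 8
Reactants: 13 methyl (1S,2R)-3,3-dimethyl-2-[2-(2-methyl-1,3-dioxolan-2-yl)ethyl]cyclobutane-1-carboxylate
Product: 14 (1S,2R)-N-methoxy-N,3,3-trimethyl-2-[2-(2-methyl-1,3-dioxolan-2-yl)ethyl]cyclobutane-1-carboxamide
Conditions: MeNH(OMe)·HCl (2 equiv), i-PrMgCl (4 equiv), THF, −20 to 0 °C
Reagents that add atoms: N,O-dimethylhydroxylamine hydrochloride, CNOC.Cl
Why: Aminolysis of the ester by the magnesium amide formed in the flask from the hydroxylamine salt and i-PrMgCl. The trans arrangement is the stable one, so the basic medium does not endanger Ca.

Step 9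
Reactants: 14 (1S,2R)-N-methoxy-N,3,3-trimethyl-2-[2-(2-methyl-1,3-dioxolan-2-yl)ethyl]cyclobutane-1-carboxamide; 15 (3-bromopropoxy)(tert-butyl)dimethylsilane
Product: 17 4-[(tert-butyldimethylsilyl)oxy]-1-{(1S,2R)-3,3-dimethyl-2-[2-(2-methyl-1,3-dioxolan-2-yl)ethyl]cyclobutyl}butan-1-one, via 3-(tert-butyldimethylsilyloxy)propylmagnesium bromide 16 (not isolated)
Conditions: 15, Mg turnings, THF, 40 °C; then 14, THF, 0 °C to rt; aq. NH4Cl
Reagents that add atoms: none
Why: Grignard addition to an N-methoxy-N-methylamide stops at the chelated tetrahedral adduct, which gives the ketone only on work-up, so no tertiary alcohol should form. The ketal and silyl ether are inert.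

Step 10
Reactants: 17 4-[(tert-butyldimethylsilyl)oxy]-1-{(1S,2R)-3,3-dimethyl-2-[2-(2-methyl-1,3-dioxolan-2-yl)ethyl]cyclobutyl}butan-1-one
Product: 18 tert-butyl[(4-{(1S,2R)-3,3-dimethyl-2-[2-(2-methyl-1,3-dioxolan-2-yl)ethyl]cyclobutyl}pent-4-en-1-yl)oxy]dimethylsilane
Conditions: Ph3PCH3Br (2 equiv), KOtBu (1.9 equiv), THF, 0 °C to rt
Reagents that add atoms: methyltriphenylphosphonium bromide, C[P+](c1ccccc1)(c1ccccc1)c1ccccc1.[Br-]
Why: Wittig methylenation with the non-stabilised ylide. Any reversible enolisation at Ca is harmless because the trans isomer is the thermodynamic one, and once the alkene is formed Ca is no longer acidic.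

Step 11
Reactants: 18 tert-butyl[(4-{(1S,2R)-3,3-dimethyl-2-[2-(2-methyl-1,3-dioxolan-2-yl)ethyl]cyclobutyl}pent-4-en-1-yl)oxy]dimethylsilane
Product: 19 4-[(1S,2R)-3,3-dimethyl-2-(3-oxobutyl)cyclobutyl]pent-4-en-1-ol
Conditions: 1 M aq. HCl/THF (1:3), rt; NaHCO3 work-up
Reagents that add atoms: water, O
Why: Dilute aqueous acid hydrolyses the dioxolane through its oxocarbenium ion and cleaves the primary silyl ether in one operation. At this acidity and temperature protonation of the 1,1-disubstituted alkene should be far slower, and neither stereocentre is acidic.

Step 12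
Reactants: 19 4-[(1S,2R)-3,3-dimethyl-2-(3-oxobutyl)cyclobutyl]pent-4-en-1-ol; 20 linoleic acid, (9Z,12Z)-octadeca-9,12-dienoic acid
Product: 21 IN0146, 4-[(1S,2R)-3,3-dimethyl-2-(3-oxobutyl)cyclobutyl]pent-4-en-1-yl (9Z,12Z)-octadeca-9,12-dienoate
Conditions: EDC·HCl (1.5 equiv), DMAP (0.2 equiv), CH2Cl2, 0 °C to rt, argon, dark
Reagents that add atoms: none
Why: Steglich esterification of a primary alcohol under neutral conditions. The skipped diene enters only here and afterwards meets no acid, strong base or hydrogenation catalyst.

## Compound list

1 | 3,3-dimethylcyclobutane-1-carboxylic acid | CC1(C)CC(C1)C(=O)O | starting material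
2 | 2,3,5,6-tetrafluoro-4-(trifluoromethyl)aniline | Nc1c(F)c(F)c(C(F)(F)F)c(F)c1F | starting material
3 | 3,3-dimethylcyclobutane-1-carbonyl chloride | CC1(C)CC(C1)C(=O)Cl | intermediate
4 | N-[2,3,5,6-tetrafluoro-4-(trifluoromethyl)phenyl]-3,3-dimethylcyclobutane-1-carboxamide | CC1(C)CC(C1)C(=O)Nc1c(F)c(F)c(C(F)(F)F)c(F)c1F | intermediate
5 | but-3-yn-2-one | CC(=O)C#C | starting material
6 | 2-ethynyl-2-methyl-1,3-dioxolane | C#CC1(C)OCCO1 | intermediate
7 | chlorobis(cyclopentadienyl)[(E)-2-(2-methyl-1,3-dioxolan-2-yl)ethenyl]zirconium (cyclopentadienyl rings drawn σ-bonded) | CC1(/C=C/[Zr](Cl)(C2C=CC=C2)C2C=CC=C2)OCCO1 | intermediate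
8 | 2-[(E)-2-iodoethenyl]-2-methyl-1,3-dioxolane | CC1(/C=C/I)OCCO1 | intermediate
9 | (1R,2R)-N-[2,3,5,6-tetrafluoro-4-(trifluoromethyl)phenyl]-3,3-dimethyl-2-[(E)-2-(2-methyl-1,3-dioxolan-2-yl)ethenyl]cyclobutane-1-carboxamide | O=C(Nc1c(F)c(F)c(C(F)(F)F)c(F)c1F)[C@@H]2CC(C)(C)[C@@H]2/C=C/C3(C)OCCO3 | intermediate
10 | (1R,2R)-N-[2,3,5,6-tetrafluoro-4-(trifluoromethyl)phenyl]-3,3-dimethyl-2-[2-(2-methyl-1,3-dioxolan-2-yl)ethyl]cyclobutane-1-carboxamide | O=C(Nc1c(F)c(F)c(C(F)(F)F)c(F)c1F)[C@@H]2CC(C)(C)[C@@H]2CCC3(C)OCCO3 | intermediate
11 | tert-butyl N-{(1R,2R)-3,3-dimethyl-2-[2-(2-methyl-1,3-dioxolan-2-yl)ethyl]cyclobutane-1-carbonyl}-N-[2,3,5,6-tetrafluoro-4-(trifluoromethyl)phenyl]carbamate | CC(C)(C)OC(=O)N(c1c(F)c(F)c(C(F)(F)F)c(F)c1F)C(=O)[C@@H]2CC(C)(C)[C@@H]2CCC3(C)OCCO3 | intermediate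
12 | methyl (1R,2R)-3,3-dimethyl-2-[2-(2-methyl-1,3-dioxolan-2-yl)ethyl]cyclobutane-1-carboxylate (cis) | COC(=O)[C@@H]1CC(C)(C)[C@@H]1CCC2(C)OCCO2 | intermediate
13 | methyl (1S,2R)-3,3-dimethyl-2-[2-(2-methyl-1,3-dioxolan-2-yl)ethyl]cyclobutane-1-carboxylate (trans) | COC(=O)[C@H]1CC(C)(C)[C@@H]1CCC2(C)OCCO2 | intermediate
14 | (1S,2R)-N-methoxy-N,3,3-trimethyl-2-[2-(2-methyl-1,3-dioxolan-2-yl)ethyl]cyclobutane-1-carboxamide | CON(C)C(=O)[C@H]1CC(C)(C)[C@@H]1CCC2(C)OCCO2 | intermediate
15 | (3-bromopropoxy)(tert-butyl)dimethylsilane | BrCCCO[Si](C)(C)C(C)(C)C | starting material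
16 | 3-(tert-butyldimethylsilyloxy)propylmagnesium bromide | CC(C)(C)[Si](C)(C)OCCC[Mg]Br | intermediate
17 | 4-[(tert-butyldimethylsilyl)oxy]-1-{(1S,2R)-3,3-dimethyl-2-[2-(2-methyl-1,3-dioxolan-2-yl)ethyl]cyclobutyl}butan-1-one | CC(C)(C)[Si](C)(C)OCCCC(=O)[C@H]1CC(C)(C)[C@@H]1CCC2(C)OCCO2 | intermediate
18 | tert-butyl[(4-{(1S,2R)-3,3-dimethyl-2-[2-(2-methyl-1,3-dioxolan-2-yl)ethyl]cyclobutyl}pent-4-en-1-yl)oxy]dimethylsilane | C=C(CCCO[Si](C)(C)C(C)(C)C)[C@H]1CC(C)(C)[C@@H]1CCC2(C)OCCO2 | intermediate
19 | 4-[(1S,2R)-3,3-dimethyl-2-(3-oxobutyl)cyclobutyl]pent-4-en-1-ol | C=C(CCCO)[C@H]1CC(C)(C)[C@@H]1CCC(C)=O | intermediate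
20 | linoleic acid, (9Z,12Z)-octadeca-9,12-dienoic acid | CCCCC/C=C\C/C=C\CCCCCCCC(=O)O | starting material
21 | IN0146, 4-[(1S,2R)-3,3-dimethyl-2-(3-oxobutyl)cyclobutyl]pent-4-en-1-yl (9Z,12Z)-octadeca-9,12-dienoate | C=C(CCCOC(=O)CCCCCCC/C=C\C/C=C\CCCCC)[C@H]1CC(C)(C)[C@@H]1CCC(C)=O | target

## Step count and risks

Total: 12 steps. Longest linear sequence: 11 steps (5 to 21 through steps 2 to 12); from acid 1 the line is 10 steps (steps 1 and 4 to 12).

Step 4 (key step). The most likely failure is slow or unselective palladation at a methylene flanked by the quaternary Cc. That would show as low conversion, weak discrimination between the enantiotopic methylenes, or a second alkenylation at Cb once forcing conditions are used. The fallback gives up C–H functionalisation and buys the ring with its stereocentres. The keto alcohol 19 has exactly the carbon skeleton and the trans (R)-Cd/(S)-Ca configuration of the commercial sesquiterpene (−)-β-caryophyllene F1 cut at its endocyclic trisubstituted alkene. This fallback therefore sets out from no numbered compound of the route: it starts from F1, makes compounds 1 to 18 unnecessary and comes back to the route at 19. One equivalent of ozone in CH2Cl2/MeOH at −78 °C should attack the strained, more electron-rich endocyclic E alkene of F1 well before the exocyclic methylene. Reduction of the ozonide with Me2S should then give 4-[(1S,2R)-3,3-dimethyl-2-(3-oxobutyl)cyclobutyl]pent-4-enal F2. NaBH(OAc)3, or NaBH4 at −78 °C, reduces the aldehyde in preference to the methyl ketone and delivers 19, from which step 12 follows.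

Step 7. Methoxide may attack the carbamate carbonyl in place of the hindered acyl carbonyl, which removes the activating group and returns 10, or it may displace a ring fluorine of the electron-poor aryl group before the acyl transfer, or the epimerisation at the ester stage may stop short of completion. The fallback sets out from 11 and moves both the cleavage and the epimerisation. LiOH/H2O2 in THF/water, whose small hydroperoxide anion favours the acyl carbonyl, should give after careful acidification to about pH 5 (1R,2R)-3,3-dimethyl-2-[2-(2-methyl-1,3-dioxolan-2-yl)ethyl]cyclobutane-1-carboxylic acid F3. Coupling with N,O-dimethylhydroxylamine (EDC·HCl, HOBt, i-Pr2NEt) gives the cis amide (1R,2R)-N-methoxy-N,3,3-trimethyl-2-[2-(2-methyl-1,3-dioxolan-2-yl)ethyl]cyclobutane-1-carboxamide F4. Grignard reagent 16 then gives the cis ketone 4-[(tert-butyldimethylsilyl)oxy]-1-{(1R,2R)-3,3-dimethyl-2-[2-(2-methyl-1,3-dioxolan-2-yl)ethyl]cyclobutyl}butan-1-one F5. Its α-hydrogen is far more acidic than that of an ester, so DBU in CH2Cl2 or K2CO3 in MeOH should equilibrate it to the trans ketone, and the route is rejoined at 17.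

Step 10. The basic ylide may enolise the α-branched ketone faster than it adds, so that conversion stalls. The fallback sets out from 17 and uses a Peterson olefination with a non-basic nucleophile. Me3SiCH2Li with anhydrous CeCl3 in THF at −78 °C adds to the carbonyl group without enolisation and should give 5-[(tert-butyldimethylsilyl)oxy]-2-{(1S,2R)-3,3-dimethyl-2-[2-(2-methyl-1,3-dioxolan-2-yl)ethyl]cyclobutyl}-1-(trimethylsilyl)pentan-2-ol F6 as a mixture of carbinol epimers. KH in THF then induces syn elimination of silanolate from either epimer, and the route is rejoined at 18.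

Step 11. Acid may act on the alkene as well as on the protecting groups: protonation of the 1,1-disubstituted alkene would lead to double-bond migration or, through the cyclobutylcarbinyl cation, to ring expansion. The fallback sets out from 18 and separates the two deprotections so that the alkene never meets a mineral acid. TBAF in THF gives 4-{(1S,2R)-3,3-dimethyl-2-[2-(2-methyl-1,3-dioxolan-2-yl)ethyl]cyclobutyl}pent-4-en-1-ol F7. Esterification with 20 (EDC·HCl, DMAP, CH2Cl2) gives 4-{(1S,2R)-3,3-dimethyl-2-[2-(2-methyl-1,3-dioxolan-2-yl)ethyl]cyclobutyl}pent-4-en-1-yl (9Z,12Z)-octadeca-9,12-dienoate F8. Pyridinium p-toluenesulfonate in acetone/water at 40 °C then hydrolyses the ketal, and the fallback ends at 21.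

## Further compounds

F1 | step 4 | (−)-β-caryophyllene, (1R,4E,9S)-4,11,11-trimethyl-8-methylidenebicyclo[7.2.0]undec-4-ene | C=C(CC/C=C(\C)CC3)[C@H]1CC(C)(C)[C@@H]13
F2 | step 4 | 4-[(1S,2R)-3,3-dimethyl-2-(3-oxobutyl)cyclobutyl]pent-4-enal | C=C(CCC=O)[C@H]1CC(C)(C)[C@@H]1CCC(C)=O
F3 | step 7 | (1R,2R)-3,3-dimethyl-2-[2-(2-methyl-1,3-dioxolan-2-yl)ethyl]cyclobutane-1-carboxylic acid | OC(=O)[C@@H]1CC(C)(C)[C@@H]1CCC2(C)OCCO2
F4 | step 7 | (1R,2R)-N-methoxy-N,3,3-trimethyl-2-[2-(2-methyl-1,3-dioxolan-2-yl)ethyl]cyclobutane-1-carboxamide | CON(C)C(=O)[C@@H]1CC(C)(C)[C@@H]1CCC2(C)OCCO2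
F5 | step 7 | 4-[(tert-butyldimethylsilyl)oxy]-1-{(1R,2R)-3,3-dimethyl-2-[2-(2-methyl-1,3-dioxolan-2-yl)ethyl]cyclobutyl}butan-1-one | CC(C)(C)[Si](C)(C)OCCCC(=O)[C@@H]1CC(C)(C)[C@@H]1CCC2(C)OCCO2
F6 | step 10 | 5-[(tert-butyldimethylsilyl)oxy]-2-{(1S,2R)-3,3-dimethyl-2-[2-(2-methyl-1,3-dioxolan-2-yl)ethyl]cyclobutyl}-1-(trimethylsilyl)pentan-2-ol | C[Si](C)(C)CC(O)(CCCO[Si](C)(C)C(C)(C)C)[C@H]1CC(C)(C)[C@@H]1CCC2(C)OCCO2
F7 | step 11 | 4-{(1S,2R)-3,3-dimethyl-2-[2-(2-methyl-1,3-dioxolan-2-yl)ethyl]cyclobutyl}pent-4-en-1-ol | C=C(CCCO)[C@H]1CC(C)(C)[C@@H]1CCC2(C)OCCO2
F8 | step 11 | 4-{(1S,2R)-3,3-dimethyl-2-[2-(2-methyl-1,3-dioxolan-2-yl)ethyl]cyclobutyl}pent-4-en-1-yl (9Z,12Z)-octadeca-9,12-dienoate | C=C(CCCOC(=O)CCCCCCC/C=C\C/C=C\CCCCC)[C@H]1CC(C)(C)[C@@H]1CCC2(C)OCCO2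
A1 | alternative 1 | cyclohex-2-en-1-one | O=C1C=CCCC1
A2 | alternative 1 | 2-methylpropene | C=C(C)C
A3 | alternative 1 | (1R,6R)-7,7-dimethylbicyclo[4.2.0]octan-2-one | O=C1CCC[C@H]2C(C)(C)C[C@@H]12
A4 | alternative 2 | tert-butyl (4E)-2-diazo-4-methyl-7-(2-methyl-1,3-dioxolan-2-yl)hept-4-enoate | CC(C)(C)OC(=O)C(=[N+]=[N-])C/C(C)=C/CCC1(C)OCCO1
A5 | alternative 2 | tert-butyl 3-methyl-2-exo-[2-(2-methyl-1,3-dioxolan-2-yl)ethyl]bicyclo[1.1.0]butane-1-carboxylate | CC(C)(C)OC(=O)[C@]12C[C@@]1(C)[C@@H]2CCC3(C)OCCO3
A6 | alternative 2 | tert-butyl (1S,2R)-3,3-dimethyl-2-[2-(2-methyl-1,3-dioxolan-2-yl)ethyl]cyclobutane-1-carboxylate | CC(C)(C)OC(=O)[C@H]1CC(C)(C)[C@@H]1CCC2(C)OCCO2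
A7 | alternative 3 | methyl 4,4-dimethylcyclobut-1-ene-1-carboxylate | COC(=O)C1=CCC1(C)C
A8 | alternative 3 | tert-butyldimethyl{[4-(4,4,5,5-tetramethyl-1,3,2-dioxaborolan-2-yl)pent-4-en-1-yl]oxy}silane | C=C(CCCO[Si](C)(C)C(C)(C)C)B1OC(C)(C)C(C)(C)O1
A9 | alternative 3 | methyl (1R,2S)-2-[5-(tert-butyldimethylsilyloxy)pent-1-en-2-yl]-4,4-dimethylcyclobutane-1-carboxylate | C=C(CCCO[Si](C)(C)C(C)(C)C)[C@H]1CC(C)(C)[C@@H]1C(=O)OC
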